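**Assumption:** The absolute configuration is taken from the given SMILES (iridoid numbering 1S,7S,8R,9S). The Pd-ligand and ketoreductase (KRED) enantiopreferences are assumed selectable to match it, and the C1 anomers of 21 are assumed separable. Iridoid numbering: C1 acetal, O2, C3, C4, C5–C9 ring, C10 on C8, C11 on C4.

## Retrosynthetic overview
1. The target comes from late C11 CH2OH acetylation, with C11 carried as an allyl ester. That ester is the vinylogous-carbonate (push–pull) group that lets a formylacetate enol close onto a C9–CH(OMe)2 acetal to give the C1 lactol, which is then acylated.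
2. The cyclopentene comes from a 3-substituted cyclopentenone: the C5 side chain by Michael addition then Saegusa–Ito oxidation, C7–OH by a ketoreductase, and the C8 quaternary carbinol by α′-hydroxylation then hydroxymethylation anti to C9.
3. C9 (and the cis C7–O) comes from Pd-catalysed desymmetrization of a meso cyclopentene diacetate with nitromethane, followed by Nef reaction to the acetal.
4. Ring order: the cyclopentene is made first and the dihydropyran last, after all oxidation-sensitive steps on the carbocycle.

## Forward route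

**Step 1**
Reactants: 1 cis-3,5-diacetoxycyclopentene (meso); 2 nitromethane
Product: 3 (1S,4R)-cis-4-(nitromethyl)cyclopent-2-en-1-yl acetate
Conditions: Pd2(dba)3·CHCl3 (2.5 mol %), Trost DACH-phenyl ligand (7.5 mol %, whichever enantiomer gives (1S,4R)-3), MeNO2 (5 equiv), Et3N, CH2Cl2, 23 °C
Reagents that add atoms: nitromethane, C[N+](=O)[O-]
Why: Trost Pd-catalysed asymmetric allylic alkylation (desymmetrization) ionizes one enantiotopic acetate, and the nitronate attacks anti to Pd, giving net retention. This sets C9 and C7 cis, and is the first stereocentre step.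

**Step 2**
Reactants: 3
Product: 4 (1S,4R)-cis-4-(dimethoxymethyl)cyclopent-2-en-1-yl acetate
Conditions: (i) DBU (1.1 equiv), MeOH, 0 °C; (ii) add the nitronate solution to H2SO4/MeOH (1:3), –40 → 0 °C; NaHCO3 quench
Reagents that add atoms: methanol, CO
Why: Nef reaction of the primary nitronate in methanol gives the dimethyl acetal (the C1 aldehyde oxidation level, protected). Acetate-protected C7 avoids a cis-1,4 bicyclic acetal, and no stereocentre is touched.

**Step 3**
Reactants: 4
Product: 5 (1S,4R)-cis-4-(dimethoxymethyl)cyclopent-2-en-1-ol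
Conditions: K2CO3, MeOH, 23 °C
Reagents that add atoms: none
Why: Zemplén-type methanolysis of the acetate; the acetal is base-stable and both stereocentres are retained.

**Step 4**
Reactants: 5
Product: 6 (R)-4-(dimethoxymethyl)cyclopent-2-en-1-one
Conditions: Dess–Martin periodinane, NaHCO3, CH2Cl2, 0 °C
Reagents that add atoms: none
Why: Oxidation of the allylic alcohol destroys the C7 stereocentre (it is reset by the enzyme in step 10) and keeps C9. The enone is used immediately because 4-substituted cyclopentenones racemize by γ-deprotonation.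

**Step 5**
Reactants: 6
Product: 7 (4S,5R)-4-(dimethoxymethyl)-5-hydroxycyclopent-2-en-1-one
Conditions: LDA (1.05 equiv), THF, –78 °C; then Davis oxaziridine, –78 °C
Reagents that add atoms: (±)-2-(phenylsulfonyl)-3-phenyloxaziridine, O1C(c2ccccc2)N1S(=O)(=O)c1ccccc1
Why: Kinetic enolization is regiospecific at C8 (the other α-carbon is vinylic). Davis α-hydroxylation occurs anti to the C9 acetal, giving trans OH; this centre is erased in step 6.

**Step 6**
Reactants: 7; 8 formaldehyde (monomeric)
Product: 9 (4S,5R)-4-(dimethoxymethyl)-5-hydroxy-5-(hydroxymethyl)cyclopent-2-en-1-one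
Conditions: LDA (2.2 equiv), THF, –78 °C; then CH2O in THF, –78 → –40 °C
Reagents that add atoms: formaldehyde, C=O
Why: The planar enediolate undergoes aldol hydroxymethylation anti to the C9 acetal, so C10 ends trans to C1 and the oxygen cis to C1. This builds the C8 quaternary carbinol with the target relative configuration.

**Step 7**
Reactants: 9
Product: 10 (4S,5R)-5-[(tert-butyldimethylsilyloxy)methyl]-4-(dimethoxymethyl)-5-hydroxycyclopent-2-en-1-one
Conditions: TBSCl (1.05 equiv), imidazole, DMF, 0 °C
Reagents that add atoms: TBSCl, CC(C)(C)[Si](C)(C)Cl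
Why: Silylation is selective for the unhindered primary C10–OH; the tertiary C8–OH stays free.

**Step 8**
Reactants: 10; 11 allyl (trimethylsilyl)acetate
Product: 12 allyl 2-[(2S,3R)-3-(TBSO-methyl)-2-(dimethoxymethyl)-3-hydroxy-4-oxocyclopentyl]acetate (C5 side chain trans to C9 substituent)
Conditions: TBAF (10 mol %), THF, –20 → 0 °C
Reagents that add atoms: allyl (trimethylsilyl)acetate, C[Si](C)(C)CC(=O)OCC=C
Why: Fluoride releases an ester enolate that adds 1,4 to the enone at C5. These are non-acidic conditions, so the acetal survives, and the C5 stereocentre is erased in step 9.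

**Step 9**
Reactants: 12
Product: 13 allyl 2-[(4R,5S)-4-(TBSO-methyl)-5-(dimethoxymethyl)-4-hydroxy-3-oxocyclopent-1-en-1-yl]acetate
Conditions: (i) TMSOTf (2.2 equiv), Et3N (4 equiv), CH2Cl2, 0 °C; (ii) Pd(OAc)2 (1.1 equiv), MeCN, 23 °C; aq. AcOH/THF work-up
Reagents that add atoms: none
Why: Saegusa–Ito oxidation. The silyl enol ether can only form toward C6 because C8 is quaternary, and the enone C5=C6 is regenerated carrying the C5 side chain. The work-up removes TMS from the tertiary alcohol.

**Step 10**
Reactants: 13
Product: 14 allyl 2-[(3S,4R,5S)-4-(TBSO-methyl)-5-(dimethoxymethyl)-3,4-dihydroxycyclopent-1-en-1-yl]acetate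
Conditions: KRED (commercial ketoreductase panel hit), NADP+ (0.5 mol %), glucose dehydrogenase, D-glucose (2 equiv), KPi pH 7.0/DMSO (9:1), 30 °C
Reagents that add atoms: none
Why: An NADPH-dependent ketoreductase (oxidoreductase) delivers hydride to one face of the C7 ketone, giving the 7S alcohol trans to C8–OH. This is enzyme-controlled rather than substrate-controlled, since both faces are flanked by C8 substituents.

**Step 11**
Reactants: 14
Product: 15 C7-TBS ether of 14, (3S,4R,5S)
Conditions: TBSOTf (1.1 equiv), 2,6-lutidine, CH2Cl2, –78 → 0 °C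
Reagents that add atoms: TBSOTf, CC(C)(C)[Si](C)(C)OS(=O)(=O)C(F)(F)F
Why: Silylating the secondary alcohol (no new stereocentre) stops the C7 oxygen acting as a leaving group in the next, strongly basic step; the hindered tertiary C8–OH stays free.

**Step 12**
Reactants: 15; 16 ethyl formate
Product: 17 allyl 3-oxo-2-[(3S,4R,5S)-3-(TBSO)-4-(TBSO-methyl)-5-(dimethoxymethyl)-4-hydroxycyclopent-1-en-1-yl]propanoate (exists as enol/aldehyde tautomers)
Conditions: LiHMDS (3.2 equiv), THF, –78 °C; then HCO2Et (6 equiv), –78 → 0 °C; aq. NH4Cl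
Reagents that add atoms: ethyl formate, CCOC=O
Why: Claisen-type formylation of the extended ester enolate at C4 installs C3; no stereocentre is formed because C4 becomes sp2.

**Step 13**
Reactants: 17
Product: 18 allyl (7S,8R,9S)-1-hydroxy-7-(TBSO)-8-hydroxy-8-(TBSO-methyl)cyclopenta[c]pyran-4-carboxylate (C1 lactol, anomer mixture)
Conditions: PPTS (0.3 equiv), acetone/H2O (9:1), 45 °C
Reagents that add atoms: water, O
Why: Acetal hydrolysis gives the C1 aldehyde, which is trapped by the C3 enol oxygen (intramolecular hemiacetalization). The push–pull vinylogous carbonate drives ring closure, and C9 (not acidic) keeps its configuration.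

**Step 14**
Reactants: 18
Product: 19 allyl (7S,8R,9S)-1,7,8-trihydroxy-8-(hydroxymethyl)cyclopenta[c]pyran-4-carboxylate
Conditions: HF·pyridine, THF/pyridine (4:1), 0 → 23 °C
Reagents that add atoms: none
Why: Fluoride removes both silyl ethers under near-neutral conditions while the push–pull lactol is still stable.

**Step 15**
Reactants: 19
Product: 20 C10 acetate of 19
Conditions: Novozym 435 (Candida antarctica lipase B), isopropenyl acetate (1.1 equiv), MTBE, 25 °C
Reagents that add atoms: isopropenyl acetate, CC(=C)OC(C)=O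
Why: A lipase (hydrolase) transesterification is selective for the unhindered primary C10–OH over the hindered C7 secondary, the C8 tertiary OH and the lactol OH, under neutral conditions.

**Step 16**
Reactants: 20
Product: 21 allyl (1S,7S,8R,9S)-10-acetoxy-1,7-bis(isovaleryloxy)-8-hydroxy-cyclopenta[c]pyran-4-carboxylate
Conditions: isovaleryl chloride (2.6 equiv), pyridine (6 equiv), DMAP (0.1 equiv), CH2Cl2, 0 °C; separate anomers by chromatography
Reagents that add atoms: isovaleryl chloride, CC(C)CC(=O)Cl
Why: Acylation of C7–OH (retention) and the anomeric OH gives both acylal anomers (the lactol equilibrates through the open form); the desired 1S acylal, with OiVal cis to H9, is isolated. The tertiary C8–OH is inert.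

**Step 17**
Reactants: 21
Product: 22 (1S,7S,8R,9S)-10-acetoxy-1,7-bis(isovaleryloxy)-8-hydroxycyclopenta[c]pyran-4-carboxylic acid
Conditions: Pd(PPh3)4 (5 mol %), PhSiH3 (2 equiv), CH2Cl2, 0 °C
Reagents that add atoms: none
Why: Tsuji–Trost-type deallylation with silane as the allyl acceptor is neutral and leaves the acylal and the other esters intact.

**Step 18**
Reactants: 22
Product: 23 (1S,7S,8R,9S)-10-acetoxy-11-hydroxy-1,7-bis(isovaleryloxy)-8-hydroxy compound (C11 CH2OH)
Conditions: (i) i-BuOCOCl (1.2 equiv), N-methylmorpholine (1.2 equiv), THF, –15 °C; (ii) NaBH4 (3 equiv), H2O, 0 °C, 10 min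
Reagents that add atoms: none
Why: The mixed anhydride is reduced by borohydride much faster than the esters or acylal, so the ester oxidation level at C11 drops to the alcohol without a strong hydride.

**Step 19**
Reactants: 23
Product: 24 10-acetoxyvaltrathydrin
Conditions: Ac2O (3 equiv), pyridine, DMAP (5 mol %), CH2Cl2, 0 °C
Reagents that add atoms: acetic anhydride, CC(=O)OC(C)=O
Why: Acetylation of the primary C11–OH; the tertiary C8–OH is unreactive, and all ring stereocentres are unchanged.

## Compound list
1 | cis-3,5-diacetoxycyclopentene (meso) | CC(=O)O[C@@H]1C=C[C@H](OC(C)=O)C1 | starting material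
2 | nitromethane | C[N+](=O)[O-] | starting material
3 | (1S,4R)-cis-4-(nitromethyl)cyclopent-2-en-1-yl acetate | CC(=O)O[C@@H]1C=C[C@H](C[N+](=O)[O-])C1 | intermediate
4 | (1S,4R)-cis-4-(dimethoxymethyl)cyclopent-2-en-1-yl acetate | COC(OC)[C@@H]1C[C@H](OC(C)=O)C=C1 | intermediate
5 | (1S,4R)-cis-4-(dimethoxymethyl)cyclopent-2-en-1-ol | COC(OC)[C@@H]1C[C@H](O)C=C1 | intermediate
6 | (R)-4-(dimethoxymethyl)cyclopent-2-en-1-one | COC(OC)[C@@H]1CC(=O)C=C1 | intermediate
7 | (4S,5R)-4-(dimethoxymethyl)-5-hydroxycyclopent-2-en-1-one | COC(OC)[C@@H]1[C@@H](O)C(=O)C=C1 | intermediate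
8 | formaldehyde | C=O | starting material
9 | (4S,5R)-4-(dimethoxymethyl)-5-hydroxy-5-(hydroxymethyl)cyclopent-2-en-1-one | COC(OC)[C@@H]1[C@@](O)(CO)C(=O)C=C1 | intermediate
10 | (4S,5R)-5-(TBSO-methyl)-4-(dimethoxymethyl)-5-hydroxycyclopent-2-en-1-one | COC(OC)[C@@H]1[C@@](O)(CO[Si](C)(C)C(C)(C)C)C(=O)C=C1 | intermediate
11 | allyl (trimethylsilyl)acetate | C[Si](C)(C)CC(=O)OCC=C | starting material
12 | Michael adduct (C5 trans to C9; C5 configuration not defined in SMILES) | COC(OC)[C@@H]1[C@@](O)(CO[Si](C)(C)C(C)(C)C)C(=O)C[C@H]1CC(=O)OCC=C | intermediate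
13 | enone after Saegusa–Ito oxidation | COC(OC)[C@@H]1[C@@](O)(CO[Si](C)(C)C(C)(C)C)C(=O)C=C1CC(=O)OCC=C | intermediate
14 | C7 allylic alcohol (KRED product) | COC(OC)[C@@H]1[C@@](O)(CO[Si](C)(C)C(C)(C)C)[C@@H](O)C=C1CC(=O)OCC=C | intermediate
15 | C7-TBS ether | COC(OC)[C@@H]1[C@@](O)(CO[Si](C)(C)C(C)(C)C)[C@@H](O[Si](C)(C)C(C)(C)C)C=C1CC(=O)OCC=C | intermediate
16 | ethyl formate | CCOC=O | starting material
17 | formylacetate (aldehyde tautomer; C4 not defined) | COC(OC)[C@@H]1[C@@](O)(CO[Si](C)(C)C(C)(C)C)[C@@H](O[Si](C)(C)C(C)(C)C)C=C1C(C=O)C(=O)OCC=C | intermediate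
18 | bicyclic lactol, bis-TBS (C1 not defined) | C=CCOC(=O)C1=COC(O)[C@H]2C1=C[C@H](O[Si](C)(C)C(C)(C)C)[C@]2(O)CO[Si](C)(C)C(C)(C)C | intermediate
19 | tetrol (C1 not defined) | C=CCOC(=O)C1=COC(O)[C@H]2C1=C[C@H](O)[C@]2(O)CO | intermediate
20 | C10 acetate (C1 not defined) | C=CCOC(=O)C1=COC(O)[C@H]2C1=C[C@H](O)[C@]2(O)COC(C)=O | intermediate
21 | allyl ester bis-isovalerate | C=CCOC(=O)C1=CO[C@@H](OC(=O)CC(C)C)[C@H]2C1=C[C@H](OC(=O)CC(C)C)[C@]2(O)COC(C)=O | intermediate
22 | C11 carboxylic acid | OC(=O)C1=CO[C@@H](OC(=O)CC(C)C)[C@H]2C1=C[C@H](OC(=O)CC(C)C)[C@]2(O)COC(C)=O | intermediate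
23 | C11 alcohol | OCC1=CO[C@@H](OC(=O)CC(C)C)[C@H]2C1=C[C@H](OC(=O)CC(C)C)[C@]2(O)COC(C)=O | intermediate
24 | 10-acetoxyvaltrathydrin | CC(=O)OCC1=CO[C@@H](OC(=O)CC(C)C)[C@H]2C1=C[C@H](OC(=O)CC(C)C)[C@]2(O)COC(C)=O | target

## Totals
Total steps: 19. Longest linear sequence: 19 (all steps are linear from 1).

**Three steps most likely to fail**
1. **Step 6 (enediolate hydroxymethylation; C8 quaternary centre).** It may suffer retro-aldol or poor anti selectivity.
   Fallback (different approach): α′-methylenate enone 6 (LDA, Eschenmoser's salt, then MeI/base). Reduce the C7 ketone to the 7-epi allylic alcohol and epoxidize the exocyclic alkene syn to C7–OH (VO(acac)2/t-BuOOH). Open the epoxide at C10 with AcOH, then invert C7 by Mitsunobu with isovaleric acid.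
2. **Step 10 (KRED on an α-quaternary enone).** Substrate acceptance or diastereoselectivity may be poor.
   Fallback (different approach): replace enzyme control by catalyst control, using CBS (of the handedness that favours the 7S alcohol) or Ru-TsDPEN asymmetric reduction. If the 7-epimer forms, oxidize and use Mitsunobu inversion with p-nitrobenzoic acid.
3. **Step 18 (mixed-anhydride NaBH4 reduction next to the acylal).** The acylal may be attacked or the activated acid may reduce sluggishly.
   Fallback (different approach): reorder so that ester reduction precedes acylation. Silylate the lactol of 18 (C1–OTBS), reduce the C11 ester with DIBAL, acetylate, remove the silyl groups with buffered TBAF, then do the lipase acetylation and the isovaleryl acylation last.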